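## Analysis of the target

The target is a dihydrochalcone whose phloroglucinol ring is fused to a seven-membered cyclic ether. This is a 2,5-dihydro-1-benzoxepine in which O1, C2H2, C3(CH3)=C4H and C5H2 bridge the adjacent aromatic carbons C9a and C5a. The benzene ring is pentasubstituted: free hydroxyls at C6 and C8, the 3-(3,4-dihydroxyphenyl)propanoyl group at C7 between them, and a single hydrogen at C9, so the ring oxygen O1 lies para to the ketone. There is no stereocentre; the only stereochemical element is the trisubstituted C3=C4 olefin, and the ring forces it to be cis. The sensitive groups are the catechol (oxidation in base and air), the allyl aryl ether, the doubly activated C5 methylene (olefin migration or ring opening under base) and the very electron-rich arene. The difficulty is twofold: closing a seven-membered ring with the olefin out of conjugation with the arene, and telling three phloroglucinol oxygens apart so that the ether is para and the two hydroxyls ortho to the acyl group. The plan rests on one observation: C5, C5a, C9a and O1 are the four atoms of an ortho-quinone methide, and C2, C3 and C4 are a 2-substituted allyl unit, so the oxepine is a [4+3] adduct.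

## Retrosynthetic reasoning

**18 from 17.** The four aryl O–CH2OCH3 bonds are cut last. MOM ethers are chosen because the two on the benzoxepine later direct a metalation, and because all four survive base, hydride and organolithium reagents and fall in one acidic operation.

**17 from 12 and 15 (through 16).** The C7–C(=O) bond is cut. C7 is the only ring carbon flanked by two MOM ethers, so deprotonation of 12 should give aryllithium 16 at that position, and acyl transfer from Weinreb amide 15 stops at the ketone. Cutting here keeps the ketone out of all hydride steps and leaves a benzoxepine 12 with no functionality other than its protecting groups. The forward reaction has to metalate C7–H ahead of C9–H and the allylic methylenes.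

**15 from 14 and 13.** The amide C–N bond and the two catechol O–MOM bonds are cut, leading back to the acid 13. The amide is formed first so that only two protecting-group bonds have to be made.

**12 from 11, 10 and 9.** The ring methyl is traced back to an ester carbon, by way of the allylic bromide 11 and the allylic alcohol 10. The annulation that builds the ring needs an electron-withdrawing group on the central allyl carbon, and an ester can be taken down to CH3 by two hydride reductions and one substitution without moving the olefin. The forward steps must deliver hydride to the exocyclic carbon only.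

**9 from 4 and 6 (through 7 and 8).** The C4–C5 bond and the O1–C2 bond are cut together. This is the point of greatest simplification: both ring bonds come from one operation, the partners are achiral and easily made, and the olefin geometry cannot be wrong. Sulfone 4 is a stable precursor of quinone methide 7, and carbonate 6 is the precursor of the allylic ylide 8 under phosphine catalysis. The forward reaction has to join the phosphorus-bearing carbon of 8 to the methylene of 7 and then close the ring through oxygen at the far allyl terminus, not at the near one.

**4 from 3, 2 and 1; 6 from 5.** The C–S bond of 4 is cut to the salicyl alcohol 3, which comes from aldehyde 2 and this from the trihydroxybenzaldehyde 1. The hydroxyl that stays free in 2 is the one hydrogen-bonded to the aldehyde; it is the one that becomes O1, which fixes the position of the ring oxygen from the first step. Carbonate 6 is the tert-butyl carbonate of the commercial hydroxymethyl acrylate 5.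

## Alternatives that were turned down

**Alternative 1: aryl ether closure by copper catalysis on the complete ketone.**
- Disconnection: the C9a–O1 bond, made last. The substrate is the bromo (Z)-allylic alcohol A2, which already carries the ketone and all four MOM ethers.
- Forward key step: CuI (copper iodide), 3,4,7,8-tetramethyl-1,10-phenanthroline and Cs2CO3 would couple the primary alcohol with the aryl bromide to give A1, which is identical with 17.
- For it: the acyl group is in place before the ring is closed, so no organolithium touches the finished heterocycle. The bromide is para to the ketone, which helps oxidative addition to monovalent copper. The product is one step from the target.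
- Against it: A2 is a hexasubstituted benzene with four kinds of substituent, each to be placed regioselectively. Its (Z)-trisubstituted allylic alcohol must be made stereodefined and must keep its geometry above 100 °C in the presence of carbonate. The closure forms a seven-membered ring at a carbon with two ortho substituents. The copper alkoxide of an allylic alcohol can lose a β-hydride, which leads to an enal and to hydrodebromination, and the ketone is enolisable.
- Comparison: Alternative 1 is stronger on the acyl group. The chosen strategy offers instead a ring closure at room temperature that forms two bonds from two simple partners, an olefin geometry that needs no control, and a shorter sequence.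

**Alternative 2: one-carbon ring expansion of a 4H-chromene.**
- Disconnection: C3 with its methyl is inserted as a carbene carbon between C2 and C4, starting from the chromene A4.
- Forward key step: the carbenoid from 1,1-dichloroethane and n-BuLi would add to the enol ether double bond of A4. AgBF4 would then ionise the chloride with opening of the three-membered ring, and Et3SiH would reduce the oxocarbenium ion to A3, which is identical with 12.
- For it: the methyl-bearing oxepine arrives directly, so the three steps that turn the ester into CH3 are saved. On step count this is the stronger route.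
- Against it: n-BuLi is present together with an arene that is lithiated easily between its MOM ethers. The chloro(methyl)carbenoid rearranges readily to vinyl chloride. Only the adduct epimer with chlorine on the concave face can open in the disrotatory sense that keeps the allyl cation inside the ring, and the addition does not control that centre. The alkoxyallyl cation can take hydride at either terminus, lose a proton, or alkylate the electron-rich ring, and AgBF4 is a Lewis acid towards MOM ethers. A4 is itself a labile enol ether. The late acylation remains the same as in the chosen route.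
- Comparison: the chosen strategy is longer by the ester adjustment, but each bond is made by a polar step whose regiochemistry follows from the structure of the partners.

**Alternative 3: biomimetic etherification of a hydroxylated prenyl chain.**
- Disconnection: the O1–C2 bond. The substrate is the C-alkylated triol ketone A6 with a (Z)-4-hydroxy-3-methylbut-2-enyl chain.
- Forward key step: PPh3 and DIAD would activate the allylic alcohol of A6, and the phenol para to the ketone would displace it to give A5, the target with only the catechol protected.
- For it: the ketone and the carbon chain are present from the start, only the catechol is protected, and no organometallic step is needed. The para hydroxyl is the most acidic and is not chelated. On protecting-group economy this is the strongest of the four.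
- Against it: the chain sits between two hydroxyls, and either can close a seven-membered ring; only hydrogen bonding to the ketone tells them apart. Attack of a phenol at the internal olefin carbon (5-exo, SN2') would give an isopropenyl dihydrobenzofuran and competes with the seven-membered SN2 closure. Three free phenols invite intermolecular etherification. A6 itself requires C-alkylation of an acylphloroglucinol (C versus O, mono versus bis) with a Z-configured oxygenated prenyl unit, which is the less accessible geometry.
- Comparison: the chosen strategy spends more protecting-group steps. In return the oxygen regiochemistry is unambiguous, because 4 has a single free phenol, and the ring closure is not in competition with a five-membered one of comparable ease.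

Key step: step 5

## Route

**Step 1**
Reactants: 1 2,4,6-trihydroxybenzaldehyde
Product: 2 2-hydroxy-4,6-bis(methoxymethoxy)benzaldehyde
Conditions: MOMCl (2.2 equiv), i-Pr2NEt (2.5 equiv), CH2Cl2, 0 °C to rt
Reagents that add atoms: chloromethyl methyl ether (MOMCl), COCCl
Why: Williamson-type MOM protection; the 4-hydroxyl and one of the two equivalent ortho hydroxyls are alkylated, after which the remaining ortho hydroxyl is locked in a hydrogen bond to the aldehyde and reacts much more slowly, so two equivalents should stop at 2.

**Step 2**
Reactants: 2 2-hydroxy-4,6-bis(methoxymethoxy)benzaldehyde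
Product: 3 2-(hydroxymethyl)-3,5-bis(methoxymethoxy)phenol
Conditions: NaBH4 (1.0 equiv), THF–MeOH, 0 °C, short reaction time; cold aq. NH4Cl; crude used at once
Reagents that add atoms: none
Why: Borohydride 1,2-reduction of the aldehyde; low temperature and a near-neutral work-up should keep the electron-rich salicyl alcohol from ionising, and the MOM ethers are inert to hydride.

**Step 3**
Reactants: 3 2-(hydroxymethyl)-3,5-bis(methoxymethoxy)phenol
Product: 4 3,5-bis(methoxymethoxy)-2-[(4-methylphenyl)sulfonylmethyl]phenol
Conditions: p-TolSO2Na (2 equiv), AcOH, THF–H2O, rt
Reagents that add atoms: sodium p-toluenesulfinate, Cc1ccc(cc1)S(=O)[O-].[Na+]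
Why: Acid-promoted substitution of the benzylic hydroxyl; the 2,4,6-trioxygenated benzylic position ionises even in acetic acid, the soft sulfinate sulfur captures it to give the sulfone as the thermodynamic product, and the buffered medium is too weakly acidic to cleave aryl MOM ethers at room temperature.

**Step 4**
Reactants: 5 methyl 2-(hydroxymethyl)acrylate
Product: 6 methyl 2-[(tert-butoxycarbonyloxy)methyl]acrylate
Conditions: Boc2O (1.1 equiv), DMAP (10 mol %), CH2Cl2, 0 °C to rt
Reagents that add atoms: di-tert-butyl dicarbonate (Boc2O), CC(C)(C)OC(=O)OC(=O)OC(C)(C)C
Why: DMAP-catalysed O-acylation of the primary allylic alcohol, the standard preparation of Morita–Baylis–Hillman carbonates.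

**Step 5**
Reactants: 4 3,5-bis(methoxymethoxy)-2-[(4-methylphenyl)sulfonylmethyl]phenol; 6 methyl 2-[(tert-butoxycarbonyloxy)methyl]acrylate
Product: 9 methyl 6,8-bis(methoxymethoxy)-2,5-dihydro-1-benzoxepine-3-carboxylate, via o-quinone methide 7 (not isolated), via allylic phosphorus ylide 8 (not isolated)
Conditions: 6 (1.3 equiv), PPh3 (20 mol %), Cs2CO3 (1.5 equiv), CH2Cl2, rt
Reagents that add atoms: none
Why: This is a Lewis-base-catalysed [4+3] annulation of a Morita–Baylis–Hillman carbonate with an o-quinone methide made in the flask, a known reaction type for 2-(sulfonylmethyl)phenols and their aza analogues. PPh3 adds to 6 in an SN2' sense and expels tert-butyl carbonate, which loses CO2; the tert-butoxide deprotonates the allylphosphonium salt to ylide 8, while Cs2CO3 deprotonates phenol 4, whose phenolate expels p-toluenesulfinate to give quinone methide 7. The phosphorus-bearing carbon of 8 adds to the exocyclic methylene of 7 with rearomatisation as the driving force, forming the C4–C5 bond and a phenolate. The phenolate closes the oxepine by a 7-endo-trig oxa-Michael addition to the acrylate CH2 followed by E1cB loss of PPh3 (a net intramolecular SN2'), which forms the O1–C2 bond, returns the catalyst and leaves the olefin at C3=C4 in conjugation with the ester. No stereocentre is created, and the ring olefin can only be cis. The step needs periselectivity for [4+3] over [4+1], the latter being a 5-exo-tet displacement of PPh3 at the carbon that has just bonded; the unhindered, unsubstituted acrylate terminus and the poor SN2 reactivity of a secondary phosphonium carbon should favour the seven-membered ring. It also needs sulfinate loss from the phenolate of 4 to outrun O-allylation of that phenolate, and the two MOM ethers ortho and para to the benzylic carbon accelerate the loss. The position of the ring oxygen is not in question, because 4 has a single free phenol.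

**Step 6**
Reactants: 9 methyl 6,8-bis(methoxymethoxy)-2,5-dihydro-1-benzoxepine-3-carboxylate
Product: 10 [6,8-bis(methoxymethoxy)-2,5-dihydro-1-benzoxepin-3-yl]methanol
Conditions: i-Bu2AlH (2.5 equiv), CH2Cl2, −78 °C; aq. KNaC4H4O6 (potassium sodium tartrate)
Reagents that add atoms: none
Why: 1,2-Reduction of the conjugated ester to the allylic alcohol; at −78 °C neither the MOM ethers nor the allyl aryl ether should react, and the olefin stays at C3=C4.

**Step 7**
Reactants: 10 [6,8-bis(methoxymethoxy)-2,5-dihydro-1-benzoxepin-3-yl]methanol
Product: 11 3-(bromomethyl)-6,8-bis(methoxymethoxy)-2,5-dihydro-1-benzoxepine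
Conditions: CBr4 (1.3 equiv), PPh3 (1.4 equiv), CH2Cl2, 0 °C
Reagents that add atoms: carbon tetrabromide, BrC(Br)(Br)Br
Why: Appel bromination of the primary allylic alcohol under neutral conditions that MOM ethers tolerate; the primary bromide with the trisubstituted olefin is also the thermodynamically preferred allylic isomer.

**Step 8**
Reactants: 11 3-(bromomethyl)-6,8-bis(methoxymethoxy)-2,5-dihydro-1-benzoxepine
Product: 12 6,8-bis(methoxymethoxy)-3-methyl-2,5-dihydro-1-benzoxepine
Conditions: LiEt3BH (1.5 equiv), THF, 0 °C
Reagents that add atoms: none
Why: SN2 displacement of the unhindered primary allylic bromide by hydride; direct attack at CH2Br is favoured over SN2' attack at the substituted C4, so the olefin keeps its place and the former ester carbon becomes the ring methyl.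

**Step 9**
Reactants: 13 3-(3,4-dihydroxyphenyl)propanoic acid
Product: 14 3-(3,4-dihydroxyphenyl)-N-methoxy-N-methylpropanamide
Conditions: MeNHOMe·HCl (1.2 equiv), EDC·HCl (1.2 equiv), HOBt (1.0 equiv), Et3N (2.2 equiv), DMF, 0 °C to rt, under N2
Reagents that add atoms: N,O-dimethylhydroxylamine hydrochloride, CNOC.Cl
Why: Carbodiimide/HOBt amide coupling; the amine is far more nucleophilic than the catechol hydroxyls, any aryl ester formed in passing is aminolysed, and exclusion of air protects the catechol.

**Step 10**
Reactants: 14 3-(3,4-dihydroxyphenyl)-N-methoxy-N-methylpropanamide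
Product: 15 3-[3,4-bis(methoxymethoxy)phenyl]-N-methoxy-N-methylpropanamide
Conditions: MOMCl (2.5 equiv), i-Pr2NEt (3 equiv), CH2Cl2, 0 °C to rt
Reagents that add atoms: chloromethyl methyl ether (MOMCl), COCCl
Why: Williamson-type MOM protection of both phenols; the Weinreb amide has no N–H and is inert to the alkylating agent.

**Step 11**
Reactants: 12 6,8-bis(methoxymethoxy)-3-methyl-2,5-dihydro-1-benzoxepine; 15 3-[3,4-bis(methoxymethoxy)phenyl]-N-methoxy-N-methylpropanamide
Product: 17 3-[3,4-bis(methoxymethoxy)phenyl]-1-[6,8-bis(methoxymethoxy)-3-methyl-2,5-dihydro-1-benzoxepin-7-yl]propan-1-one, via 7-lithio benzoxepine 16 (not isolated)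
Conditions: n-BuLi (1.05 equiv), THF, −20 to 0 °C; then 15 (1.1 equiv), −78 to 0 °C; aq. NH4Cl
Reagents that add atoms: none
Why: Directed ortho-metalation followed by Weinreb ketone synthesis; C7–H is the only ring hydrogen flanked by two MOM ethers, whose joint coordination of n-BuLi should make it the kinetically most acidic site, ahead of C9–H and the allylic methylenes, and the aryllithium adds only once because the chelated tetrahedral intermediate persists until the quench.

**Step 12**
Reactants: 17 3-[3,4-bis(methoxymethoxy)phenyl]-1-[6,8-bis(methoxymethoxy)-3-methyl-2,5-dihydro-1-benzoxepin-7-yl]propan-1-one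
Product: 18 1-(6,8-dihydroxy-3-methyl-2,5-dihydro-1-benzoxepin-7-yl)-3-(3,4-dihydroxyphenyl)propan-1-one (target)
Conditions: 3 M aq. HCl–MeOH (1:5), 40 °C, under N2
Reagents that add atoms: none
Why: Acid-catalysed acetal exchange with methanol removes the four MOM groups; the two next to the ketone leave fastest through hydrogen-bond assistance, the trisubstituted olefin and the allyl aryl ether should tolerate dilute acid at this temperature, and air is excluded for the catechol.

## Compound list

1 | 2,4,6-trihydroxybenzaldehyde | O=Cc1c(O)cc(O)cc1O | starting material
2 | 2-hydroxy-4,6-bis(methoxymethoxy)benzaldehyde | O=Cc1c(O)cc(OCOC)cc1OCOC | intermediate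
3 | 2-(hydroxymethyl)-3,5-bis(methoxymethoxy)phenol | OCc1c(O)cc(OCOC)cc1OCOC | intermediate
4 | 3,5-bis(methoxymethoxy)-2-[(4-methylphenyl)sulfonylmethyl]phenol | Cc1ccc(S(=O)(=O)Cc2c(O)cc(OCOC)cc2OCOC)cc1 | intermediate
5 | methyl 2-(hydroxymethyl)acrylate | C=C(CO)C(=O)OC | starting material
6 | methyl 2-[(tert-butoxycarbonyloxy)methyl]acrylate | C=C(COC(=O)OC(C)(C)C)C(=O)OC | intermediate
7 | 3,5-bis(methoxymethoxy)-6-methylidenecyclohexa-2,4-dien-1-one (o-quinone methide) | C=C1C(=O)C=C(OCOC)C=C1OCOC | intermediate (not isolated)
8 | methyl 2-[(triphenyl-λ5-phosphanylidene)methyl]acrylate (allylic phosphorus ylide) | COC(=O)C(=C)C=P(c1ccccc1)(c1ccccc1)c1ccccc1 | intermediate (not isolated)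
9 | methyl 6,8-bis(methoxymethoxy)-2,5-dihydro-1-benzoxepine-3-carboxylate | COC(=O)C1=CCc2c(OCOC)cc(OCOC)cc2OC1 | intermediate
10 | [6,8-bis(methoxymethoxy)-2,5-dihydro-1-benzoxepin-3-yl]methanol | OCC1=CCc2c(OCOC)cc(OCOC)cc2OC1 | intermediate
11 | 3-(bromomethyl)-6,8-bis(methoxymethoxy)-2,5-dihydro-1-benzoxepine | BrCC1=CCc2c(OCOC)cc(OCOC)cc2OC1 | intermediate
12 | 6,8-bis(methoxymethoxy)-3-methyl-2,5-dihydro-1-benzoxepine | CC1=CCc2c(OCOC)cc(OCOC)cc2OC1 | intermediate
13 | 3-(3,4-dihydroxyphenyl)propanoic acid | OC(=O)CCc1ccc(O)c(O)c1 | starting material
14 | 3-(3,4-dihydroxyphenyl)-N-methoxy-N-methylpropanamide | CON(C)C(=O)CCc1ccc(O)c(O)c1 | intermediate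
15 | 3-[3,4-bis(methoxymethoxy)phenyl]-N-methoxy-N-methylpropanamide | CON(C)C(=O)CCc1ccc(OCOC)c(OCOC)c1 | intermediate
16 | [6,8-bis(methoxymethoxy)-3-methyl-2,5-dihydro-1-benzoxepin-7-yl]lithium | CC1=CCc2c(cc(OCOC)c([Li])c2OCOC)OC1 | intermediate (not isolated)
17 | 3-[3,4-bis(methoxymethoxy)phenyl]-1-[6,8-bis(methoxymethoxy)-3-methyl-2,5-dihydro-1-benzoxepin-7-yl]propan-1-one | CC1=CCc2c(cc(OCOC)c(C(=O)CCc3ccc(OCOC)c(OCOC)c3)c2OCOC)OC1 | intermediate
18 | 1-(6,8-dihydroxy-3-methyl-2,5-dihydro-1-benzoxepin-7-yl)-3-(3,4-dihydroxyphenyl)propan-1-one | CC1=CCc2c(cc(O)c(C(=O)CCc3ccc(O)c(O)c3)c2O)OC1 | target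

## Step count and least certain steps

Total: 12 steps. Longest linear sequence: 9 steps (1 → 2 → 3 → 4 → 9 → 10 → 11 → 12 → 17 → 18). Carbonate 6 (1 step) and amide 15 (2 steps) are made separately.

**Step 5 (key step).** The zwitterion may close at the phosphorus-bearing carbon instead of the acrylate terminus (the [4+1] mode). The phenolate of 4 may be O-allylated by the allylphosphonium salt before it has lost sulfinate. The quinone methide may oligomerise if the ylide concentration is low.
Fallback: this sets out from 4 and returns to the route at 12, so that steps 5 to 8 are bypassed and the ring is closed by olefin metathesis instead. Treatment of 4 with CH2=CHMgBr (2.5 equiv, THF, −78 to 0 °C) would release the same quinone methide and add a vinyl group to it, giving 2-allyl-3,5-bis(methoxymethoxy)phenol F1. O-Alkylation with 3-chloro-2-methylprop-1-ene and K2CO3 in DMF would give 2-allyl-1,5-bis(methoxymethoxy)-3-[(2-methylprop-2-en-1-yl)oxy]benzene F2. Ring-closing metathesis with the second-generation Grubbs catalyst, (H2IMes)(PCy3)Cl2Ru=CHPh, in CH2Cl2 at 40 °C would then give 12 directly.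

**Step 11.** Acyl transfer from the amide to the aryllithium, which has two ortho substituents, may be slow, so that enolisation of the amide returns both partners. A secondary concern is metalation straying to C9 or to the allylic methylenes if the temperature rises.
Fallback: this sets out from 12 and 15 and returns at 17, replacing acyl substitution by carbonyl addition and oxidation. Reduction of 15 with i-Bu2AlH (THF, −78 °C) would give 3-[3,4-bis(methoxymethoxy)phenyl]propanal F3. Addition of 16 (generated from 12 as in step 11) to F3 at −78 °C would give racemic 3-[3,4-bis(methoxymethoxy)phenyl]-1-[6,8-bis(methoxymethoxy)-3-methyl-2,5-dihydro-1-benzoxepin-7-yl]propan-1-ol F4. Oxidation with Dess–Martin periodinane (NaHCO3, CH2Cl2) would give 17.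

**Step 12.** The catechol MOM ethers lack the neighbouring carbonyl and need longer exposure to acid. During that time the trisubstituted olefin may add HCl or methanol or migrate.
Fallback: this sets out from 14 and 12 and returns at 18, changing the catechol protection so that acid is needed only for the two chelation-activated MOM ethers. Silylation of 14 (TBSCl, imidazole, DMF) would give 3-[3,4-bis(tert-butyldimethylsilyloxy)phenyl]-N-methoxy-N-methylpropanamide F5. Acylation of 16 with F5 would give 3-[3,4-bis(tert-butyldimethylsilyloxy)phenyl]-1-[6,8-bis(methoxymethoxy)-3-methyl-2,5-dihydro-1-benzoxepin-7-yl]propan-1-one F6. Brief treatment with dilute HCl in MeOH at rt would give 3-[3,4-bis(tert-butyldimethylsilyloxy)phenyl]-1-(6,8-dihydroxy-3-methyl-2,5-dihydro-1-benzoxepin-7-yl)propan-1-one F7. Bu4NF buffered with AcOH (THF, 0 °C) would then give 18.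

**Step 3 (with the labile alcohol of step 2).** The salicyl alcohol may ionise too early and self-condense. It may be over-reduced to the methyl compound during step 2. MOM groups may be lost if the acid has to be strengthened.
Fallback: this sets out from 2 and returns at 4, avoiding both alcohol 3 and any acid. Reductive amination of 2 (Me2NH, NaBH(OAc)3, 1,2-dichloroethane) would give 2-[(dimethylamino)methyl]-3,5-bis(methoxymethoxy)phenol F8. Quaternisation (MeI, MeCN) would give [2-hydroxy-4,6-bis(methoxymethoxy)benzyl]trimethylammonium iodide F9. Warming F9 with p-TolSO2Na in MeCN–H2O would release the quinone methide under near-neutral conditions and trap it as sulfone 4.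

## Further compounds

F1 | step 5 | 2-allyl-3,5-bis(methoxymethoxy)phenol | C=CCc1c(O)cc(OCOC)cc1OCOC
F2 | step 5 | 2-allyl-1,5-bis(methoxymethoxy)-3-[(2-methylprop-2-en-1-yl)oxy]benzene | C=CCc1c(OCC(C)=C)cc(OCOC)cc1OCOC
F3 | step 11 | 3-[3,4-bis(methoxymethoxy)phenyl]propanal | O=CCCc1ccc(OCOC)c(OCOC)c1
F4 | step 11 | 3-[3,4-bis(methoxymethoxy)phenyl]-1-[6,8-bis(methoxymethoxy)-3-methyl-2,5-dihydro-1-benzoxepin-7-yl]propan-1-ol (racemic) | CC1=CCc2c(cc(OCOC)c(C(O)CCc3ccc(OCOC)c(OCOC)c3)c2OCOC)OC1
F5 | step 12 | 3-[3,4-bis(tert-butyldimethylsilyloxy)phenyl]-N-methoxy-N-methylpropanamide | CON(C)C(=O)CCc1ccc(O[Si](C)(C)C(C)(C)C)c(O[Si](C)(C)C(C)(C)C)c1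
F6 | step 12 | 3-[3,4-bis(tert-butyldimethylsilyloxy)phenyl]-1-[6,8-bis(methoxymethoxy)-3-methyl-2,5-dihydro-1-benzoxepin-7-yl]propan-1-one | CC1=CCc2c(cc(OCOC)c(C(=O)CCc3ccc(O[Si](C)(C)C(C)(C)C)c(O[Si](C)(C)C(C)(C)C)c3)c2OCOC)OC1
F7 | step 12 | 3-[3,4-bis(tert-butyldimethylsilyloxy)phenyl]-1-(6,8-dihydroxy-3-methyl-2,5-dihydro-1-benzoxepin-7-yl)propan-1-one | CC1=CCc2c(cc(O)c(C(=O)CCc3ccc(O[Si](C)(C)C(C)(C)C)c(O[Si](C)(C)C(C)(C)C)c3)c2O)OC1
F8 | step 3 | 2-[(dimethylamino)methyl]-3,5-bis(methoxymethoxy)phenol | CN(C)Cc1c(O)cc(OCOC)cc1OCOC
F9 | step 3 | [2-hydroxy-4,6-bis(methoxymethoxy)benzyl]trimethylammonium iodide | C[N+](C)(C)Cc1c(O)cc(OCOC)cc1OCOC.[I-]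
A1 | alternative 1 | 3-[3,4-bis(methoxymethoxy)phenyl]-1-[6,8-bis(methoxymethoxy)-3-methyl-2,5-dihydro-1-benzoxepin-7-yl]propan-1-one (identical with 17) | CC1=CCc2c(cc(OCOC)c(C(=O)CCc3ccc(OCOC)c(OCOC)c3)c2OCOC)OC1
A2 | alternative 1 | 1-{4-bromo-3-[(2Z)-4-hydroxy-3-methylbut-2-en-1-yl]-2,6-bis(methoxymethoxy)phenyl}-3-[3,4-bis(methoxymethoxy)phenyl]propan-1-one | C/C(CO)=C/Cc1c(Br)cc(OCOC)c(C(=O)CCc2ccc(OCOC)c(OCOC)c2)c1OCOC
A3 | alternative 2 | 6,8-bis(methoxymethoxy)-3-methyl-2,5-dihydro-1-benzoxepine (identical with 12) | CC1=CCc2c(OCOC)cc(OCOC)cc2OC1
A4 | alternative 2 | 5,7-bis(methoxymethoxy)-4H-chromene | C1=COc2cc(OCOC)cc(OCOC)c2C1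
A5 | alternative 3 | 3-[3,4-bis(methoxymethoxy)phenyl]-1-(6,8-dihydroxy-3-methyl-2,5-dihydro-1-benzoxepin-7-yl)propan-1-one | CC1=CCc2c(cc(O)c(C(=O)CCc3ccc(OCOC)c(OCOC)c3)c2O)OC1
A6 | alternative 3 | 3-[3,4-bis(methoxymethoxy)phenyl]-1-{2,4,6-trihydroxy-3-[(2Z)-4-hydroxy-3-methylbut-2-en-1-yl]phenyl}propan-1-one | C/C(CO)=C/Cc1c(O)cc(O)c(C(=O)CCc2ccc(OCOC)c(OCOC)c2)c1O
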